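**Retrosynthetic overview**

1. The target is a (2S)-flavanone (ring A benzo, ring C pyranone, ring B 4-hydroxyphenyl) whose O6 is the 4'-ether oxygen of apigenin. The last unmaskings are benzyl ethers and the 5-OMe group to OH, and C–B to C–OH at C4' of ring B (the boronate keeps C2 an electron-neutral benzylic carbon until ring C is closed).
2. Key disconnection: ring C at O1–C2 and C4–C4a, giving phenol 8 (ring A already carrying the whole flavone) and the (R)-β-lactone 15 as a strained chiral C3 1,3-dielectrophile. Both bonds form in one flask: strain-driven SN2 opening, then Friedel–Crafts acylation.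
3. Enabling feature: in ring A, O5, O6 and O7 sit on adjacent carbons and O1 is para to O6. With O5 masked as a second methyl ether the phenol has a mirror plane through C8a and C6, so C4a and C8 are the same carbon, each flanked by O1 and OMe, and the peri C4=O later singles out the O5 methyl group. C2 (benzylic) and C4 (acyl) are 1,3-related, which maps onto a β-lactone.
4. Phenol 8: diaryl ether by SNAr, chalcone, iodine/DMSO closure of the flavone pyranone ring, then Br to OH.
5. Ring order: flavone pyranone ring (step 3), temporary β-lactone (step 8), flavanone ring C (step 9).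

Key step: step 9

Assumption: acetophenone 4 is taken as purchasable; otherwise it is one benzylation step from 2',4',6'-trihydroxyacetophenone.
Assumption: the (R,R)-configured transfer-hydrogenation catalyst is taken to give the (R)-carbinol, as with simple aryl ketones; if the sense proved opposite, the (S,S)-catalyst would be used.

**Route**

Step 1
Reactants: 1 4-bromo-2,6-dimethoxyphenol; 2 4-fluorobenzaldehyde
Product: 3 4-(4-bromo-2,6-dimethoxyphenoxy)benzaldehyde
Conditions: K2CO3, DMF, 130 °C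
Reagents that add atoms: none
Why: Nucleophilic aromatic substitution (SNAr) in which the para-formyl group activates the C–F bond toward the electron-rich 2,6-dimethoxyphenoxide, while the bromide is inert and marks the carbon that later carries O1.

Step 2
Reactants: 3 4-(4-bromo-2,6-dimethoxyphenoxy)benzaldehyde; 4 1-[2,4-bis(benzyloxy)-6-hydroxyphenyl]ethan-1-one
Product: 5 (E)-1-[2,4-bis(benzyloxy)-6-hydroxyphenyl]-3-[4-(4-bromo-2,6-dimethoxyphenoxy)phenyl]prop-2-en-1-one
Conditions: KOH (50% aq.), EtOH/THF, rt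
Reagents that add atoms: none
Why: Claisen–Schmidt condensation (aldol addition, then E1cB dehydration) should give the E-configured 2'-hydroxychalcone, the chelated phenol needing no protection.

Step 3
Reactants: 5 (E)-1-[2,4-bis(benzyloxy)-6-hydroxyphenyl]-3-[4-(4-bromo-2,6-dimethoxyphenoxy)phenyl]prop-2-en-1-one
Product: 6 5,7-bis(benzyloxy)-2-[4-(4-bromo-2,6-dimethoxyphenoxy)phenyl]-4H-chromen-4-one
Conditions: I2 (10 mol%), DMSO, 130 °C
Reagents that add atoms: none
Why: Iodine-catalysed oxidative cyclization of a 2'-hydroxychalcone (oxa-Michael closure, α-iodination, loss of HI, with DMSO as terminal oxidant) is the standard flavone synthesis and tolerates benzyl ethers and the aryl bromide.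

Step 4
Reactants: 6 5,7-bis(benzyloxy)-2-[4-(4-bromo-2,6-dimethoxyphenoxy)phenyl]-4H-chromen-4-one
Product: 8 5,7-bis(benzyloxy)-2-[4-(4-hydroxy-2,6-dimethoxyphenoxy)phenyl]-4H-chromen-4-one, via aryl pinacol boronate 7 (not isolated)
Conditions: bis(pinacolato)diboron, PdCl2(dppf) (3 mol%), KOAc, 1,4-dioxane, 90 °C; then 30% aq. H2O2, THF, 0 °C to rt
Reagents that add atoms: hydrogen peroxide, OO
Why: Miyaura borylation of the unhindered aryl bromide followed by oxidative conversion of C–B to C–O in the same flask should reveal the phenol that becomes O1, with the flavone and benzyl ethers inert.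

Step 5
Reactants: 9 4-(4,4,5,5-tetramethyl-1,3,2-dioxaborolan-2-yl)benzoic acid; 10 2,2-dimethyl-1,3-dioxane-4,6-dione (Meldrum's acid)
Product: 12 tert-butyl 3-oxo-3-[4-(4,4,5,5-tetramethyl-1,3,2-dioxaborolan-2-yl)phenyl]propanoate, via acyl Meldrum's acid 11 (not isolated)
Conditions: DCC, DMAP, CH2Cl2, 0 °C to rt; filter, aq. KHSO4 wash, evaporate; t-BuOH, toluene, 90 °C
Reagents that add atoms: tert-butanol, CC(C)(C)O
Why: Carbodiimide-mediated C-acylation of Meldrum's acid and thermolysis to an acylketene that is trapped by tert-butanol is the standard β-keto ester synthesis; the pinacol boronate is a spectator.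

Step 6
Reactants: 12 tert-butyl 3-oxo-3-[4-(4,4,5,5-tetramethyl-1,3,2-dioxaborolan-2-yl)phenyl]propanoate
Product: 13 tert-butyl (3R)-3-hydroxy-3-[4-(4,4,5,5-tetramethyl-1,3,2-dioxaborolan-2-yl)phenyl]propanoate
Conditions: RuCl[(R,R)-TsDPEN](p-cymene) (1 mol%), HCO2H/Et3N (5:2), 30 °C
Reagents that add atoms: none
Why: Asymmetric transfer hydrogenation of an aryl β-keto ester, in which the chiral diamine ligand controls the face of hydride delivery and should set the (R)-carbinol.

Step 7
Reactants: 13 tert-butyl (3R)-3-hydroxy-3-[4-(4,4,5,5-tetramethyl-1,3,2-dioxaborolan-2-yl)phenyl]propanoate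
Product: 14 (3R)-3-hydroxy-3-[4-(4,4,5,5-tetramethyl-1,3,2-dioxaborolan-2-yl)phenyl]propanoic acid
Conditions: TFA, CH2Cl2, 0 °C
Reagents that add atoms: none
Why: Acidolysis of the tert-butyl ester (loss of isobutene) breaks no bond at the stereocenter, and the electron-neutral boryl-aryl group should keep the benzylic carbinol from ionizing.

Step 8
Reactants: 14 (3R)-3-hydroxy-3-[4-(4,4,5,5-tetramethyl-1,3,2-dioxaborolan-2-yl)phenyl]propanoic acid
Product: 15 (4R)-4-[4-(4,4,5,5-tetramethyl-1,3,2-dioxaborolan-2-yl)phenyl]oxetan-2-one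
Conditions: PhSO2Cl, pyridine, 0 to 4 °C
Reagents that add atoms: none
Why: β-Lactonization by carboxyl-group activation (mixed sulfonic–carboxylic anhydride, 4-exo-trig attack of the hydroxyl) leaves the C–O bond at the stereocenter intact, so the (R)-configuration is retained.

Step 9
Reactants: 8 5,7-bis(benzyloxy)-2-[4-(4-hydroxy-2,6-dimethoxyphenoxy)phenyl]-4H-chromen-4-one; 15 (4R)-4-[4-(4,4,5,5-tetramethyl-1,3,2-dioxaborolan-2-yl)phenyl]oxetan-2-one
Product: 18 (2S)-6-{4-[5,7-bis(benzyloxy)-4-oxo-4H-chromen-2-yl]phenoxy}-5,7-dimethoxy-2-[4-(4,4,5,5-tetramethyl-1,3,2-dioxaborolan-2-yl)phenyl]-2,3-dihydro-4H-chromen-4-one, via cesium carboxylate 16 (not isolated), via mixed trifluoroacetic anhydride 17 (not isolated)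
Conditions: Cs2CO3 (1.0 equiv), MeCN, 25 to 40 °C; evaporate; TFAA, TFA/CH2Cl2 (1:4), 0 °C to rt
Reagents that add atoms: none
Why: Proposed new method: the cesium phenoxide of 8 should open β-lactone 15 at its benzylic ring carbon by SN2 alkyl–oxygen cleavage, the release of four-ring strain making the O1–C2 bond irreversible and leaving carboxylate 16, which TFAA converts into mixed anhydride 17 that acylates the ring carbon ortho to O1 to form C4–C4a. The closest known reaction types are the alkyl–oxygen opening of β-lactones by phenoxide, carboxylate and azide nucleophiles and the TFAA-mediated cyclization of 3-aryloxypropanoic acids to chroman-4-ones, here merged into one stereospecific (3+3) annulation. Ring C closes through C4–C4a in a 6-exo-trig electrophilic aromatic substitution, whereas the O1–C2 bond is made intermolecularly and closes no ring. C2 is set by inversion of the (R)-configured lactone carbon to (S), the control element being the stereocenter of 15 installed in step 6, and the boryl-substituted ring B gives no stabilized benzylic cation that could scramble it in TFA. The step needs O- over C-alkylation and alkyl–oxygen cleavage over acyl attack or elimination, which the soft cesium phenoxide in a polar aprotic solvent and the benzylic SN2 carbon should secure. It also needs a single acylation site, which the mirror plane of ring A in 8 secures because both carbons ortho to O1 are identical and triply oxygen-activated, while the benzyloxylated flavone ring is deactivated by its carbonyl group.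

Step 10
Reactants: 18 (2S)-6-{4-[5,7-bis(benzyloxy)-4-oxo-4H-chromen-2-yl]phenoxy}-5,7-dimethoxy-2-[4-(4,4,5,5-tetramethyl-1,3,2-dioxaborolan-2-yl)phenyl]-2,3-dihydro-4H-chromen-4-one
Product: 19 (2S)-6-{4-[5,7-bis(benzyloxy)-4-oxo-4H-chromen-2-yl]phenoxy}-2-(4-hydroxyphenyl)-5,7-dimethoxy-2,3-dihydro-4H-chromen-4-one
Conditions: 30% aq. H2O2, THF/pH 7 phosphate buffer (NaH2PO4/Na2HPO4), 0 °C to rt
Reagents that add atoms: hydrogen peroxide, OO
Why: Ipso-oxidation of the aryl boronate (peroxide adduct, 1,2-aryl shift from boron to oxygen, hydrolysis) at neutral pH should unveil the 4'-OH without opening the base-sensitive flavanone or touching C2.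

Step 11
Reactants: 19 (2S)-6-{4-[5,7-bis(benzyloxy)-4-oxo-4H-chromen-2-yl]phenoxy}-2-(4-hydroxyphenyl)-5,7-dimethoxy-2,3-dihydro-4H-chromen-4-one
Product: 20 (2S)-6-[4-(5,7-dihydroxy-4-oxo-4H-chromen-2-yl)phenoxy]-5-hydroxy-2-(4-hydroxyphenyl)-7-methoxy-2,3-dihydro-4H-chromen-4-one (CNP0269971.1)
Conditions: BCl3, pentamethylbenzene, CH2Cl2, −78 to 0 °C; MeOH, then water
Reagents that add atoms: none
Why: BCl3 ether cleavage should remove both benzyl groups (pentamethylbenzene traps the benzyl cation) and, through chelation between the C4 carbonyl oxygen and O5, only the peri 5-methyl ether, leaving the unchelated 7-OMe and, under these non-basic conditions, the C2 configuration.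

**Compound list**

1 | 4-bromo-2,6-dimethoxyphenol | COc1cc(Br)cc(OC)c1O | starting material
2 | 4-fluorobenzaldehyde | O=Cc1ccc(F)cc1 | starting material
3 | 4-(4-bromo-2,6-dimethoxyphenoxy)benzaldehyde | COc1cc(Br)cc(OC)c1Oc1ccc(C=O)cc1 | intermediate
4 | 1-[2,4-bis(benzyloxy)-6-hydroxyphenyl]ethan-1-one | CC(=O)c1c(O)cc(OCc2ccccc2)cc1OCc1ccccc1 | starting material
5 | (E)-1-[2,4-bis(benzyloxy)-6-hydroxyphenyl]-3-[4-(4-bromo-2,6-dimethoxyphenoxy)phenyl]prop-2-en-1-one | COc1cc(Br)cc(OC)c1Oc1ccc(/C=C/C(=O)c2c(O)cc(OCc3ccccc3)cc2OCc2ccccc2)cc1 | intermediate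
6 | 5,7-bis(benzyloxy)-2-[4-(4-bromo-2,6-dimethoxyphenoxy)phenyl]-4H-chromen-4-one | COc1cc(Br)cc(OC)c1Oc1ccc(-c2cc(=O)c3c(OCc4ccccc4)cc(OCc4ccccc4)cc3o2)cc1 | intermediate
7 | 5,7-bis(benzyloxy)-2-{4-[2,6-dimethoxy-4-(4,4,5,5-tetramethyl-1,3,2-dioxaborolan-2-yl)phenoxy]phenyl}-4H-chromen-4-one | COc1cc(B2OC(C)(C)C(C)(C)O2)cc(OC)c1Oc1ccc(-c2cc(=O)c3c(OCc4ccccc4)cc(OCc4ccccc4)cc3o2)cc1 | intermediate (not isolated)
8 | 5,7-bis(benzyloxy)-2-[4-(4-hydroxy-2,6-dimethoxyphenoxy)phenyl]-4H-chromen-4-one | COc1cc(O)cc(OC)c1Oc1ccc(-c2cc(=O)c3c(OCc4ccccc4)cc(OCc4ccccc4)cc3o2)cc1 | intermediate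
9 | 4-(4,4,5,5-tetramethyl-1,3,2-dioxaborolan-2-yl)benzoic acid | OC(=O)c1ccc(B2OC(C)(C)C(C)(C)O2)cc1 | starting material
10 | 2,2-dimethyl-1,3-dioxane-4,6-dione (Meldrum's acid) | CC1(C)OC(=O)CC(=O)O1 | starting material
11 | 5-{hydroxy[4-(4,4,5,5-tetramethyl-1,3,2-dioxaborolan-2-yl)phenyl]methylidene}-2,2-dimethyl-1,3-dioxane-4,6-dione | CC1(C)OC(=O)C(=C(O)c2ccc(B3OC(C)(C)C(C)(C)O3)cc2)C(=O)O1 | intermediate (not isolated)
12 | tert-butyl 3-oxo-3-[4-(4,4,5,5-tetramethyl-1,3,2-dioxaborolan-2-yl)phenyl]propanoate | CC(C)(C)OC(=O)CC(=O)c1ccc(B2OC(C)(C)C(C)(C)O2)cc1 | intermediate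
13 | tert-butyl (3R)-3-hydroxy-3-[4-(4,4,5,5-tetramethyl-1,3,2-dioxaborolan-2-yl)phenyl]propanoate | CC(C)(C)OC(=O)C[C@@H](O)c1ccc(B2OC(C)(C)C(C)(C)O2)cc1 | intermediate
14 | (3R)-3-hydroxy-3-[4-(4,4,5,5-tetramethyl-1,3,2-dioxaborolan-2-yl)phenyl]propanoic acid | OC(=O)C[C@@H](O)c1ccc(B2OC(C)(C)C(C)(C)O2)cc1 | intermediate
15 | (4R)-4-[4-(4,4,5,5-tetramethyl-1,3,2-dioxaborolan-2-yl)phenyl]oxetan-2-one | O=C1C[C@H](c2ccc(B3OC(C)(C)C(C)(C)O3)cc2)O1 | intermediate
16 | cesium (3S)-3-(4-{4-[5,7-bis(benzyloxy)-4-oxo-4H-chromen-2-yl]phenoxy}-3,5-dimethoxyphenoxy)-3-[4-(4,4,5,5-tetramethyl-1,3,2-dioxaborolan-2-yl)phenyl]propanoate | [Cs+].[O-]C(=O)C[C@H](Oc1cc(OC)c(Oc2ccc(-c3cc(=O)c4c(OCc5ccccc5)cc(OCc5ccccc5)cc4o3)cc2)c(OC)c1)c1ccc(B2OC(C)(C)C(C)(C)O2)cc1 | intermediate (not isolated)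
17 | (3S)-3-(4-{4-[5,7-bis(benzyloxy)-4-oxo-4H-chromen-2-yl]phenoxy}-3,5-dimethoxyphenoxy)-3-[4-(4,4,5,5-tetramethyl-1,3,2-dioxaborolan-2-yl)phenyl]propanoic trifluoroacetic anhydride | O=C(OC(=O)C[C@H](Oc1cc(OC)c(Oc2ccc(-c3cc(=O)c4c(OCc5ccccc5)cc(OCc5ccccc5)cc4o3)cc2)c(OC)c1)c1ccc(B2OC(C)(C)C(C)(C)O2)cc1)C(F)(F)F | intermediate (not isolated)
18 | (2S)-6-{4-[5,7-bis(benzyloxy)-4-oxo-4H-chromen-2-yl]phenoxy}-5,7-dimethoxy-2-[4-(4,4,5,5-tetramethyl-1,3,2-dioxaborolan-2-yl)phenyl]-2,3-dihydro-4H-chromen-4-one | COc1cc2c(c(OC)c1Oc1ccc(-c3cc(=O)c4c(OCc5ccccc5)cc(OCc5ccccc5)cc4o3)cc1)C(=O)C[C@@H](c1ccc(B3OC(C)(C)C(C)(C)O3)cc1)O2 | intermediate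
19 | (2S)-6-{4-[5,7-bis(benzyloxy)-4-oxo-4H-chromen-2-yl]phenoxy}-2-(4-hydroxyphenyl)-5,7-dimethoxy-2,3-dihydro-4H-chromen-4-one | COc1cc2c(c(OC)c1Oc1ccc(-c3cc(=O)c4c(OCc5ccccc5)cc(OCc5ccccc5)cc4o3)cc1)C(=O)C[C@@H](c1ccc(O)cc1)O2 | intermediate
20 | (2S)-6-[4-(5,7-dihydroxy-4-oxo-4H-chromen-2-yl)phenoxy]-5-hydroxy-2-(4-hydroxyphenyl)-7-methoxy-2,3-dihydro-4H-chromen-4-one (CNP0269971.1) | COc1cc2c(c(O)c1Oc1ccc(-c3cc(=O)c4c(O)cc(O)cc4o3)cc1)C(=O)C[C@@H](c1ccc(O)cc1)O2 | target

**Summary**

Total step count: 11.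
Longest linear sequence: 7 steps (1, 2, 3, 4, 9, 10, 11); the lactone branch (5, 6, 7, 8, then 9, 10, 11) is equally long.

**Steps most likely to fail**

Step 9 (Proposed new method). The cascade could be diverted by attack of the phenoxide at the acyl carbon, by base-induced β-elimination of the lactone, or by C- instead of O-alkylation of the ambident phenoxide. The fallback uses known chemistry and sets out from phenol 8 and hydroxy ester 13, so steps 7 and 8 are not needed. Mitsunobu etherification (PPh3, DIAD, toluene, 0 °C) should give, with inversion at the carbinol carbon, tert-butyl (3S)-3-(4-{4-[5,7-bis(benzyloxy)-4-oxo-4H-chromen-2-yl]phenoxy}-3,5-dimethoxyphenoxy)-3-[4-(4,4,5,5-tetramethyl-1,3,2-dioxaborolan-2-yl)phenyl]propanoate F1. Treating F1 with TFA and TFAA in CH2Cl2 (ester acidolysis, mixed anhydride, Friedel–Crafts ring closure at the same symmetric ring) should bring the route back at flavanone 18.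

Step 8. Dehydration or decarboxylative fragmentation of the β-hydroxy acid, or intermolecular esterification, could outrun four-ring closure. The fallback sets out from acid 14. Thioesterification (PhSH, DCC, DMAP cat., CH2Cl2) should give S-phenyl (3R)-3-hydroxy-3-[4-(4,4,5,5-tetramethyl-1,3,2-dioxaborolan-2-yl)phenyl]propanethioate F2. A thiophilic monovalent silver salt (AgOCOCF3, Na2HPO4, MeCN, rt) then activates the thiol ester and removes the thiolate as AgSPh, so the hydroxyl closes the ring under near-neutral conditions with retention. This comes back to the route at lactone 15.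

Step 11. The strong Lewis acid could also cleave the second (7-O) methyl ether, or open ring C at the benzylic C2–O1 bond with loss of configuration. The fallback sets out from 19 and separates the two tasks. Hydrogenolysis (H2, Pd/C, EtOAc/THF, rt) should give (2S)-6-[4-(5,7-dihydroxy-4-oxo-4H-chromen-2-yl)phenoxy]-2-(4-hydroxyphenyl)-5,7-dimethoxy-2,3-dihydro-4H-chromen-4-one F3. The milder magnesium chelate reagent (MgI2·OEt2, THF/toluene, 50 °C) should then cleave only the methyl ether peri to the C4 carbonyl, coming back to the route at target 20.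

Further compounds
F1 | step 9 | tert-butyl (3S)-3-(4-{4-[5,7-bis(benzyloxy)-4-oxo-4H-chromen-2-yl]phenoxy}-3,5-dimethoxyphenoxy)-3-[4-(4,4,5,5-tetramethyl-1,3,2-dioxaborolan-2-yl)phenyl]propanoate | CC(C)(C)OC(=O)C[C@H](Oc1cc(OC)c(Oc2ccc(-c3cc(=O)c4c(OCc5ccccc5)cc(OCc5ccccc5)cc4o3)cc2)c(OC)c1)c1ccc(B2OC(C)(C)C(C)(C)O2)cc1
F2 | step 8 | S-phenyl (3R)-3-hydroxy-3-[4-(4,4,5,5-tetramethyl-1,3,2-dioxaborolan-2-yl)phenyl]propanethioate | O=C(C[C@@H](O)c1ccc(B2OC(C)(C)C(C)(C)O2)cc1)Sc1ccccc1
F3 | step 11 | (2S)-6-[4-(5,7-dihydroxy-4-oxo-4H-chromen-2-yl)phenoxy]-2-(4-hydroxyphenyl)-5,7-dimethoxy-2,3-dihydro-4H-chromen-4-one | COc1cc2c(c(OC)c1Oc1ccc(-c3cc(=O)c4c(O)cc(O)cc4o3)cc1)C(=O)C[C@@H](c1ccc(O)cc1)O2
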